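**Retrosynthetic overview**
1. Target ⇒ desilylation, NaBH4 reduction of a C11 aldehyde and C1 O‑isovalerylation of a 4‑formyl iridoid lactol, which stays an acid‑stable vinylogous ester until the last two steps.
2. Dihydropyran (ring B, formed last) ⇒ spontaneous enol‑hemiacetalisation of a trialdehyde. The trialdehyde comes from a cyclopentane carrying cis C9‑CH2OH and C5‑CH(CH2OH)2.
3. 7β‑O‑coumaroyl / 8α‑OH / 8β‑CH2OH ⇒ Steglich ester, β‑face epoxidation of the C7=C8 allylic alcohol, and Payne rearrangement‑opening with inversion at C8.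
4. The C9–C1 bond cis to the C5 chain, together with the C7=C8 alkene ⇒ Still–Wittig [2,3] shift from a 7α‑allylic alcohol. C10 ⇒ Baylis–Hillman hydroxymethylation.
5. Key C4–C5 bond ⇒ anti‑selective intermolecular Michael addition of dimethyl malonate to (S)‑4‑silyloxycyclopentenone. The cyclopentane (ring A) is supplied by the commercial monoacetate.

Assumption: the commercial monoacetate is enantiopure. Iridoid numbering (C1, C3–C11) is used for all intermediates, and β is the face of H‑5 and H‑9 in the target.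

**Step 1**
Reactants: 1 (1R,4S)-4-hydroxycyclopent-2-en-1-yl acetate
Product: 2 (1R,4S)-4-(tert-butyldimethylsilyloxy)cyclopent-2-en-1-yl acetate
Conditions: TBSCl, imidazole, DMF, 0 °C→rt
Reagents that add atoms: tert-butyldimethylsilyl chloride, CC(C)(C)[Si](C)(C)Cl
Why: Imidazole‑promoted O‑silylation (silyl ether protection) of the free allylic alcohol leaves both stereocentres untouched.

**Step 2**
Reactants: 2 (1R,4S)-4-(tert-butyldimethylsilyloxy)cyclopent-2-en-1-yl acetate
Product: 3 (1R,4S)-4-(tert-butyldimethylsilyloxy)cyclopent-2-en-1-ol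
Conditions: K2CO3 (0.1 equiv), MeOH, 0 °C
Reagents that add atoms: none
Why: Base‑catalysed transesterification (methanolysis) removes the acetate while the TBS ether survives.

**Step 3**
Reactants: 3 (1R,4S)-4-(tert-butyldimethylsilyloxy)cyclopent-2-en-1-ol
Product: 4 (S)-4-(tert-butyldimethylsilyloxy)cyclopent-2-en-1-one
Conditions: Dess–Martin periodinane, CH2Cl2, rt
Reagents that add atoms: none
Why: Dess–Martin oxidation of the allylic alcohol gives the enone under neutral conditions, so the silyloxy carbon (future C9, OTBS on the β face) keeps its configuration.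

**Step 4 (key step)**
Reactants: 4 (S)-4-(tert-butyldimethylsilyloxy)cyclopent-2-en-1-one; 5 dimethyl malonate
Product: 6 dimethyl 2-[(1R,2S)-2-(tert-butyldimethylsilyloxy)-4-oxocyclopentyl]malonate
Conditions: KOt-Bu (0.1 equiv), THF, −20 °C
Reagents that add atoms: none
Why: Intermolecular Michael addition of the soft malonate anion forms the C4–C5 bond; attack anti to the bulky β‑silyloxy group sets C5 (H‑5 β, chain α), and catalytic base at low temperature prevents β‑elimination.

**Step 5**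
Reactants: 6 dimethyl 2-[(1R,2S)-2-(tert-butyldimethylsilyloxy)-4-oxocyclopentyl]malonate
Product: 7 2-[(1R,2S)-2-(tert-butyldimethylsilyloxy)-4-hydroxycyclopentyl]propane-1,3-diol (C7 carbinol epimers)
Conditions: LiAlH4, THF, 0 °C→rt; Fieser work-up
Reagents that add atoms: none
Why: Hydride reduction turns both esters into the C3/C11 1,3‑diol (stable to the later organolithium step) and the ketone into an epimeric alcohol that is re‑oxidised in step 7.

**Step 6**
Reactants: 7 2-[(1R,2S)-2-(tert-butyldimethylsilyloxy)-4-hydroxycyclopentyl]propane-1,3-diol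
Product: 8 (3S,4R)-3-(tert-butyldimethylsilyloxy)-4-(2,2-dimethyl-1,3-dioxan-5-yl)cyclopentan-1-ol (C7 epimers)
Conditions: Me2C(OMe)2, PPTS (cat.), CH2Cl2, rt
Reagents that add atoms: 2,2-dimethoxypropane, COC(C)(C)OC
Why: Acid‑catalysed transketalisation closes the six‑membered acetonide on the primary 1,3‑diol selectively and leaves the ring alcohol free.

**Step 7**
Reactants: 8 (3S,4R)-3-(tert-butyldimethylsilyloxy)-4-(2,2-dimethyl-1,3-dioxan-5-yl)cyclopentan-1-ol
Product: 10 (S)-4-(2,2-dimethyl-1,3-dioxan-5-yl)cyclopent-2-en-1-one, via silyloxy ketone 9 (not isolated)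
Conditions: Dess–Martin periodinane, CH2Cl2, rt; then DBU, 0 °C
Reagents that add atoms: none
Why: Dess–Martin oxidation followed by E1cB β‑elimination of silanolate relocates the enone to C7(=O)–C8=C9, and brief cold DBU exposure leaves the C5 stereocentre intact.

**Step 8**
Reactants: 10 (S)-4-(2,2-dimethyl-1,3-dioxan-5-yl)cyclopent-2-en-1-one
Product: 11 (S)-4-(2,2-dimethyl-1,3-dioxan-5-yl)-2-(hydroxymethyl)cyclopent-2-en-1-one
Conditions: 37% aq HCHO, PBu3 (0.1 equiv), MeOH/CHCl3, rt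
Reagents that add atoms: formaldehyde, C=O
Why: The phosphine‑catalysed Morita–Baylis–Hillman reaction (aldol‑type α‑hydroxymethylation of the enone) installs C10 on C8, and no acidic C–H competes now that the malonate is masked.

**Step 9**
Reactants: 11 (S)-4-(2,2-dimethyl-1,3-dioxan-5-yl)-2-(hydroxymethyl)cyclopent-2-en-1-one
Product: 12 (S)-4-(2,2-dimethyl-1,3-dioxan-5-yl)-2-(triisopropylsilyloxymethyl)cyclopent-2-en-1-one
Conditions: TIPSCl, imidazole, DMF, rt
Reagents that add atoms: triisopropylsilyl chloride, CC(C)[Si](Cl)(C(C)C)C(C)C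
Why: O‑silylation with the bulky, migration‑resistant TIPS group protects C10‑OH for the strongly basic steps 11 and 12.

**Step 10**
Reactants: 12 (S)-4-(2,2-dimethyl-1,3-dioxan-5-yl)-2-(triisopropylsilyloxymethyl)cyclopent-2-en-1-one
Product: 13 (1R,4S)-4-(2,2-dimethyl-1,3-dioxan-5-yl)-2-(triisopropylsilyloxymethyl)cyclopent-2-en-1-ol (7α-OH cis to the C5 chain)
Conditions: NaBH4, CeCl3·7H2O, MeOH, −78 °C
Reagents that add atoms: none
Why: In this Luche 1,2‑reduction hydride arrives on the β face opposite the C5 side chain, giving the cis (7α) allylic alcohol; the minor epimer is removed by chromatography.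

**Step 11**
Reactants: 13 (1R,4S)-4-(2,2-dimethyl-1,3-dioxan-5-yl)-2-(triisopropylsilyloxymethyl)cyclopent-2-en-1-ol
Product: 14 tributylstannylmethyl ether of 13 (O7–CH2SnBu3)
Conditions: KH, Bu3SnCH2I, THF, 0 °C→rt
Reagents that add atoms: (iodomethyl)tributylstannane, CCCC[Sn](CI)(CCCC)CCCC
Why: Williamson etherification of the potassium alkoxide attaches the future C1 carbon to O7 without touching C7.

**Step 12**
Reactants: 14 tributylstannylmethyl ether of 13
Product: 16 [(1S,5S)-5-(2,2-dimethyl-1,3-dioxan-5-yl)-2-(triisopropylsilyloxymethyl)cyclopent-2-en-1-yl]methanol, via lithiomethyl ether 15 (not isolated)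
Conditions: n-BuLi, THF, −78 °C; H2O quench
Reagents that add atoms: none
Why: Tin–lithium exchange triggers a Still–Wittig [2,3]‑sigmatropic rearrangement whose suprafacial course carries CH2O from O7 to C9 on the α face, setting C9 (H‑9 β, C1 cis to the C5 chain) and moving the alkene to C7=C8.

**Step 13**
Reactants: 16 [(1S,5S)-5-(2,2-dimethyl-1,3-dioxan-5-yl)-2-(triisopropylsilyloxymethyl)cyclopent-2-en-1-yl]methanol
Product: 17 trityl ether of 16 (C1–OTr)
Conditions: TrCl, Et3N, DMAP (cat.), CH2Cl2, reflux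
Reagents that add atoms: trityl chloride, ClC(c1ccccc1)(c1ccccc1)c1ccccc1
Why: Tritylation gives a base‑stable, acid‑labile ether that stops C1‑OH from directing the epoxidation or attacking the epoxide, and that later leaves together with the acetonide.

**Step 14**
Reactants: 17 trityl ether of 16
Product: 18 [(4S,5S)-4-(2,2-dimethyl-1,3-dioxan-5-yl)-5-(trityloxymethyl)cyclopent-1-en-1-yl]methanol
Conditions: TBAF, THF, 0 °C→rt
Reagents that add atoms: none
Why: Fluoride desilylation frees only the C10 allylic alcohol because trityl ether and acetonide are inert to fluoride.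

**Step 15**
Reactants: 18 [(4S,5S)-4-(2,2-dimethyl-1,3-dioxan-5-yl)-5-(trityloxymethyl)cyclopent-1-en-1-yl]methanol
Product: 19 7β,8β-epoxide of 18 (oxirane anti to both α side chains; C10-OH free)
Conditions: VO(acac)2 (2 mol%), t-BuOOH, CH2Cl2, 0 °C
Reagents that add atoms: tert-butyl hydroperoxide, CC(C)(C)OO
Why: In this hydroxyl‑directed vanadium‑catalysed epoxidation of the allylic alcohol, oxygen is delivered to the open β face because both ring substituents block the α face, which sets C7–O β.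

**Step 16**
Reactants: 19 7β,8β-epoxide of 18
Product: 21 triol with 7β-OH 8α-OH and 8β-CH2OH (C1–OTr and acetonide retained), via spiro epoxide 20 (not isolated)
Conditions: 0.5 M aq NaOH, t-BuOH, 75 °C
Reagents that add atoms: water, O
Why: In the Payne rearrangement the C10 alkoxide displaces the oxirane oxygen at C8 with inversion (new C8–O α, C10 β, C7–O stays β), and hydroxide then opens the reactive terminal epoxide at primary C10 to give the trans‑7,8‑diol of the target.

**Step 17**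
Reactants: 21 triol with 7β-OH 8α-OH and 8β-CH2OH
Product: 22 C10 tert-butyldiphenylsilyl ether of 21 (7β-OH and 8α-OH free)
Conditions: TBDPSCl (1.1 equiv), imidazole, DMF, 0 °C→rt
Reagents that add atoms: tert-butyldiphenylsilyl chloride, CC(C)(C)[Si](Cl)(c1ccccc1)c1ccccc1
Why: Selective O‑silylation of the only primary hydroxyl installs an acid‑stable group that survives step 20.

**Step 18**
Reactants: 23 (E)-4-hydroxycinnamic acid (p-coumaric acid)
Product: 25 (E)-3-[4-(tert-butyldimethylsilyloxy)phenyl]acrylic acid, via bis-silyl derivative 24 (not isolated)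
Conditions: TBSCl (2.2 equiv), imidazole, DMF, rt; then THF/H2O/AcOH, rt
Reagents that add atoms: tert-butyldimethylsilyl chloride, CC(C)(C)[Si](C)(C)Cl
Why: Exhaustive silylation followed by selective hydrolysis of the labile silyl ester leaves the phenol masked and the acid free.

**Step 19**
Reactants: 22 C10 tert-butyldiphenylsilyl ether of 21; 25 (E)-3-[4-(tert-butyldimethylsilyloxy)phenyl]acrylic acid
Product: 26 7β-O-[(E)-4-(tert-butyldimethylsilyloxy)cinnamoyl] ester of 22
Conditions: DCC, DMAP (cat.), CH2Cl2, 0 °C→rt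
Reagents that add atoms: none
Why: Steglich esterification acylates the secondary 7β‑OH with retention while the tertiary 8α‑OH is unreactive.

**Step 20**
Reactants: 26 7β-O-[(E)-4-(tert-butyldimethylsilyloxy)cinnamoyl] ester of 22
Product: 27 tetraol (C1-OH C3-OH C11-OH and 8α-OH free; 7β-ester; C10-OTBDPS; ArOTBS)
Conditions: CSA (0.1 equiv), MeOH/CH2Cl2, 0 °C→rt
Reagents that add atoms: none
Why: Acid‑catalysed methanolysis removes trityl ether and acetonide in one operation, whereas the TBDPS ether, the aryl TBS ether and the ester tolerate these mild conditions.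

**Step 21**
Reactants: 27 tetraol
Product: 29 1β-hydroxy-4-formyl iridoid lactol (cis-fused cyclopenta[c]pyran; C3=C4 enol ether bearing CHO; 7β-ester; 8α-OH; 8β-CH2OTBDPS), via trialdehyde 28 (not isolated)
Conditions: DMSO, (CF3CO)2O, CH2Cl2, −78 °C; Et3N, −78→0 °C; pH 5 buffer
Reagents that add atoms: none
Why: Swern‑type oxidation activates all three primary alcohols before base is added, which avoids lactol over‑oxidation, and TFAA activation avoids chlorination of the β‑dialdehyde; the fully enolised malondialdehyde unit then adds to the cis C1 aldehyde (enol‑hemiacetalisation) to close ring B, with both formyl groups leading to the same product.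

**Step 22**
Reactants: 29 1β-hydroxy-4-formyl iridoid lactol; 30 isovaleryl chloride
Product: 31 1β-O-isovaleryl-4-formyl iridoid
Conditions: pyridine, CH2Cl2, −20→0 °C
Reagents that add atoms: none
Why: O‑acylation of the equilibrating lactol gives the anomer with the acyloxy group on the convex β face (H‑1 trans to H‑9, as in genipin esters), and the tertiary 8‑OH is inert.

**Step 23**
Reactants: 31 1β-O-isovaleryl-4-formyl iridoid
Product: 32 bis-silyl luzonoid A (C11-OH free; C10-OTBDPS; ArOTBS)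
Conditions: NaBH4, THF/MeOH, −30 °C
Reagents that add atoms: none
Why: Chemoselective 1,2‑borohydride reduction of the β‑alkoxy enal, as for 2‑formyl glycals, gives the C11 allylic alcohol without touching the two esters or the acyl acetal.

**Step 24**
Reactants: 32 bis-silyl luzonoid A
Product: 33 luzonoid A
Conditions: HF·pyridine, pyridine, THF, 0 °C→rt
Reagents that add atoms: none
Why: Pyridine‑buffered fluoride desilylation removes both silyl ethers under near‑neutral conditions, which avoids acyl migration and protects the acid‑labile enol acetal.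

**Compound list**
1 | (1R,4S)-4-hydroxycyclopent-2-en-1-yl acetate | O[C@@H]1C=C[C@H](OC(C)=O)C1 | starting material
2 | (1R,4S)-4-(tert-butyldimethylsilyloxy)cyclopent-2-en-1-yl acetate | CC(C)(C)[Si](C)(C)O[C@@H]1C=C[C@H](OC(C)=O)C1 | intermediate
3 | (1R,4S)-4-(tert-butyldimethylsilyloxy)cyclopent-2-en-1-ol | CC(C)(C)[Si](C)(C)O[C@@H]1C=C[C@H](O)C1 | intermediate
4 | (S)-4-(tert-butyldimethylsilyloxy)cyclopent-2-en-1-one | CC(C)(C)[Si](C)(C)O[C@@H]1C=CC(=O)C1 | intermediate
5 | dimethyl malonate | COC(=O)CC(=O)OC | starting material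
6 | dimethyl 2-[(1R,2S)-2-(tert-butyldimethylsilyloxy)-4-oxocyclopentyl]malonate | COC(=O)C(C(=O)OC)[C@H]1CC(=O)C[C@@H]1O[Si](C)(C)C(C)(C)C | intermediate
7 | 2-[(1R,2S)-2-(tert-butyldimethylsilyloxy)-4-hydroxycyclopentyl]propane-1,3-diol (C7 epimers) | OCC(CO)[C@H]1CC(O)C[C@@H]1O[Si](C)(C)C(C)(C)C | intermediate
8 | (3S,4R)-3-(tert-butyldimethylsilyloxy)-4-(2,2-dimethyl-1,3-dioxan-5-yl)cyclopentan-1-ol (C7 epimers) | CC1(C)OCC(CO1)[C@H]2CC(O)C[C@@H]2O[Si](C)(C)C(C)(C)C | intermediate
9 | (3S,4R)-3-(tert-butyldimethylsilyloxy)-4-(2,2-dimethyl-1,3-dioxan-5-yl)cyclopentan-1-one | CC1(C)OCC(CO1)[C@H]2CC(=O)C[C@@H]2O[Si](C)(C)C(C)(C)C | intermediate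
10 | (S)-4-(2,2-dimethyl-1,3-dioxan-5-yl)cyclopent-2-en-1-one | CC1(C)OCC(CO1)[C@H]2CC(=O)C=C2 | intermediate
11 | (S)-4-(2,2-dimethyl-1,3-dioxan-5-yl)-2-(hydroxymethyl)cyclopent-2-en-1-one | CC1(C)OCC(CO1)[C@H]2CC(=O)C(CO)=C2 | intermediate
12 | (S)-4-(2,2-dimethyl-1,3-dioxan-5-yl)-2-(triisopropylsilyloxymethyl)cyclopent-2-en-1-one | CC1(C)OCC(CO1)[C@H]2CC(=O)C(CO[Si](C(C)C)(C(C)C)C(C)C)=C2 | intermediate
13 | (1R,4S)-4-(2,2-dimethyl-1,3-dioxan-5-yl)-2-(triisopropylsilyloxymethyl)cyclopent-2-en-1-ol | CC1(C)OCC(CO1)[C@H]2C[C@@H](O)C(CO[Si](C(C)C)(C(C)C)C(C)C)=C2 | intermediate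
14 | tributylstannylmethyl ether of 13 | CC1(C)OCC(CO1)[C@H]2C[C@@H](OC[Sn](CCCC)(CCCC)CCCC)C(CO[Si](C(C)C)(C(C)C)C(C)C)=C2 | intermediate
15 | lithiomethyl ether of 13 | CC1(C)OCC(CO1)[C@H]2C[C@@H](OC[Li])C(CO[Si](C(C)C)(C(C)C)C(C)C)=C2 | intermediate
16 | [(1S,5S)-5-(2,2-dimethyl-1,3-dioxan-5-yl)-2-(triisopropylsilyloxymethyl)cyclopent-2-en-1-yl]methanol | CC1(C)OCC(CO1)[C@H]2CC=C(CO[Si](C(C)C)(C(C)C)C(C)C)[C@H]2CO | intermediate
17 | trityl ether of 16 | CC1(C)OCC(CO1)[C@H]2CC=C(CO[Si](C(C)C)(C(C)C)C(C)C)[C@H]2COC(c3ccccc3)(c4ccccc4)c5ccccc5 | intermediate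
18 | [(4S,5S)-4-(2,2-dimethyl-1,3-dioxan-5-yl)-5-(trityloxymethyl)cyclopent-1-en-1-yl]methanol | CC1(C)OCC(CO1)[C@H]2CC=C(CO)[C@H]2COC(c3ccccc3)(c4ccccc4)c5ccccc5 | intermediate
19 | 7β,8β-epoxide of 18 | CC1(C)OCC(CO1)[C@H]2C[C@@H]3O[C@]3(CO)[C@H]2COC(c4ccccc4)(c5ccccc5)c6ccccc6 | intermediate
20 | 8α,10-spiro epoxide with 7β-OH | CC1(C)OCC(CO1)[C@H]2C[C@H](O)[C@]3(CO3)[C@H]2COC(c4ccccc4)(c5ccccc5)c6ccccc6 | intermediate
21 | triol (7β-OH, 8α-OH, 8β-CH2OH) | CC1(C)OCC(CO1)[C@H]2C[C@H](O)[C@](O)(CO)[C@H]2COC(c3ccccc3)(c4ccccc4)c5ccccc5 | intermediate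
22 | C10 TBDPS ether of 21 | CC1(C)OCC(CO1)[C@H]2C[C@H](O)[C@](O)(CO[Si](c3ccccc3)(c4ccccc4)C(C)(C)C)[C@H]2COC(c5ccccc5)(c6ccccc6)c7ccccc7 | intermediate
23 | (E)-4-hydroxycinnamic acid | OC(=O)/C=C/c1ccc(O)cc1 | starting material
24 | TBS (E)-4-(TBS-oxy)cinnamate | CC(C)(C)[Si](C)(C)OC(=O)/C=C/c1ccc(O[Si](C)(C)C(C)(C)C)cc1 | intermediate
25 | (E)-3-[4-(tert-butyldimethylsilyloxy)phenyl]acrylic acid | OC(=O)/C=C/c1ccc(O[Si](C)(C)C(C)(C)C)cc1 | intermediate
26 | 7β-cinnamate ester of 22 | CC1(C)OCC(CO1)[C@H]2C[C@H](OC(=O)/C=C/c3ccc(O[Si](C)(C)C(C)(C)C)cc3)[C@](O)(CO[Si](c4ccccc4)(c5ccccc5)C(C)(C)C)[C@H]2COC(c6ccccc6)(c7ccccc7)c8ccccc8 | intermediate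
27 | tetraol | OCC(CO)[C@H]1C[C@H](OC(=O)/C=C/c2ccc(O[Si](C)(C)C(C)(C)C)cc2)[C@](O)(CO[Si](c3ccccc3)(c4ccccc4)C(C)(C)C)[C@H]1CO | intermediate
28 | trialdehyde | O=CC(C=O)[C@H]1C[C@H](OC(=O)/C=C/c2ccc(O[Si](C)(C)C(C)(C)C)cc2)[C@](O)(CO[Si](c3ccccc3)(c4ccccc4)C(C)(C)C)[C@H]1C=O | intermediate
29 | 1β-hydroxy-4-formyl iridoid lactol | O[C@@H]1OC=C(C=O)[C@H]2C[C@H](OC(=O)/C=C/c3ccc(O[Si](C)(C)C(C)(C)C)cc3)[C@](O)(CO[Si](c4ccccc4)(c5ccccc5)C(C)(C)C)[C@@H]12 | intermediate
30 | isovaleryl chloride | CC(C)CC(=O)Cl | starting material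
31 | 1β-O-isovaleryl-4-formyl iridoid | CC(C)CC(=O)O[C@@H]1OC=C(C=O)[C@H]2C[C@H](OC(=O)/C=C/c3ccc(O[Si](C)(C)C(C)(C)C)cc3)[C@](O)(CO[Si](c4ccccc4)(c5ccccc5)C(C)(C)C)[C@@H]12 | intermediate
32 | bis-silyl luzonoid A | CC(C)CC(=O)O[C@@H]1OC=C(CO)[C@H]2C[C@H](OC(=O)/C=C/c3ccc(O[Si](C)(C)C(C)(C)C)cc3)[C@](O)(CO[Si](c4ccccc4)(c5ccccc5)C(C)(C)C)[C@@H]12 | intermediate
33 | luzonoid A | CC(C)CC(=O)O[C@@H]1OC=C(CO)[C@H]2C[C@H](OC(=O)/C=C/c3ccc(O)cc3)[C@](O)(CO)[C@@H]12 | target

**Step count:** 24 steps in total. The longest linear sequence is 23 steps (steps 1–17 and 19–24).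

**Steps most likely to fail**

Step 12. The new bond forms in a crowded cis‑vicinal position, so a [1,2] shift or simple protonation of 15 may compete. The fallback sets out from 13 and returns at 16. Heat 13 with N,N‑dimethylformamide dimethyl acetal in xylene at 140 °C. The alkoxy(dimethylamino)carbene formed on O7 then undergoes a Büchi‑type [2,3] shift on the same α face, with no tin and no organolithium, and gives the cis C9 N,N-dimethylcarboxamide F1. LiBHEt3 in THF reduces this amide to the primary alcohol 16.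

Step 16. The Payne step needs an intramolecular SN2 at the fully substituted C8 and may be slow compared with direct opening. The fallback sets out from 19 and returns at 21. Stir 19 with Cs2CO3 under a CO2 atmosphere in DMF at 40 °C. The carbonate half‑ester generated on O10 opens the oxirane at C8 in a 5‑exo mode with the same inversion and gives the 8α,10-cyclic carbonate 7β-ol F2. K2CO3 in MeOH then cleaves the carbonate to triol 21.

Step 21. Oxidising a 2‑substituted 1,3‑diol to the malondialdehyde may lose the β‑oxygen by E1cB. The fallback sets out from 27 and returns at 33, and it never makes a 1,3‑dialdehyde.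
- One equivalent of TBSCl with imidazole at −20 °C silylates one of the two unhindered CH2OH groups of the propanediol unit, giving the C11 mono-TBS ether F3. The resulting C4 epimers are inconsequential.
- An ordinary Swern oxidation of the two remaining primary alcohols gives the β-silyloxy dialdehyde F4.
- Catalytic PPTS over molecular sieves promotes enolisation and hemiacetalisation to the 11-O-TBS enol lactol F5.
- Isovaleryl chloride 30 in pyridine gives the tris-silyl 1β-isovalerate F6.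
- HF·pyridine then delivers 33 directly, so the NaBH4 step is not needed.

**Further compounds**
F1 | step 12 | (1S,5R)-5-(2,2-dimethyl-1,3-dioxan-5-yl)-N,N-dimethyl-2-(triisopropylsilyloxymethyl)cyclopent-2-ene-1-carboxamide | CC1(C)OCC(CO1)[C@H]2CC=C(CO[Si](C(C)C)(C(C)C)C(C)C)[C@H]2C(=O)N(C)C
F2 | step 16 | 8α,10-cyclic carbonate 7β-ol (C1-OTr and acetonide retained) | CC1(C)OCC(CO1)[C@H]2C[C@H](O)[C@]3(COC(=O)O3)[C@H]2COC(c4ccccc4)(c5ccccc5)c6ccccc6
F3 | step 21 | C11 mono-TBS ether of 27 (C4 epimers) | OCC(CO[Si](C)(C)C(C)(C)C)[C@H]1C[C@H](OC(=O)/C=C/c2ccc(O[Si](C)(C)C(C)(C)C)cc2)[C@](O)(CO[Si](c3ccccc3)(c4ccccc4)C(C)(C)C)[C@H]1CO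
F4 | step 21 | C1,C3-dialdehyde with C11-OTBS (C4 epimers) | O=CC(CO[Si](C)(C)C(C)(C)C)[C@H]1C[C@H](OC(=O)/C=C/c2ccc(O[Si](C)(C)C(C)(C)C)cc2)[C@](O)(CO[Si](c3ccccc3)(c4ccccc4)C(C)(C)C)[C@H]1C=O
F5 | step 21 | 11-O-TBS enol lactol (1β-OH) | O[C@@H]1OC=C(CO[Si](C)(C)C(C)(C)C)[C@H]2C[C@H](OC(=O)/C=C/c3ccc(O[Si](C)(C)C(C)(C)C)cc3)[C@](O)(CO[Si](c4ccccc4)(c5ccccc5)C(C)(C)C)[C@@H]12
F6 | step 21 | tris-silyl luzonoid A (1β-O-isovaleryl; 11-OTBS; 10-OTBDPS; ArOTBS) | CC(C)CC(=O)O[C@@H]1OC=C(CO[Si](C)(C)C(C)(C)C)[C@H]2C[C@H](OC(=O)/C=C/c3ccc(O[Si](C)(C)C(C)(C)C)cc3)[C@](O)(CO[Si](c4ccccc4)(c5ccccc5)C(C)(C)C)[C@@H]12
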